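The hexasubstituted ring A is disconnected at C5–C4a (and, one step earlier, at C8–C8a). Its four adjacent oxygen-bearing carbons C5–C8 are the four ring carbons of dimethyl squarate, and C8a=C4a is the enol-ether alkene of a 2-aryl-3,4-dihydro-2H-pyran that already carries O1, C2, C3 and an oxygenated C4 of ring C. Heating the squarate 1,2-adduct, a 4-hydroxy-2,3-dimethoxy-4-(dihydropyran-6-yl)cyclobutenone, should open the four-membered ring to a dienylketene that closes and aromatises to the 5,8-dihydroxy-6,7-dimethoxyflavan in one isomerisation. Double O-methylation, oxidation at C4, dehydrogenation and desilylation then lead to the flavone.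

Key step: step 6

Assumption: the target is achiral, so all intermediates are racemic (SMILES show one enantiomer of the 2,4-cis series). The C4 oxygen is carried as a triethylsilyl ether, which has no Si–CH3 group open to metalation and is cleaved by dilute acetic acid without loss of the aryl triisopropylsilyl ethers or ionisation of the benzylic C4–O bond.

Step 1
Reactants: 1 3,4-dihydroxybenzaldehyde
Product: 2 3,4-bis(triisopropylsilyloxy)benzaldehyde
Conditions: TIPSCl, imidazole, DMAP (cat.), DMF, 25 → 40 °C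
Reagents that add atoms: triisopropylsilyl chloride, CC(C)[Si](Cl)(C(C)C)C(C)C
Why: Imidazole-promoted O-silylation of both phenols; the bulky triisopropylsilyl ethers block ortho-lithiation of ring B and should withstand t-BuLi, carbonate, mild acid and DDQ.

Step 2
Reactants: 2 3,4-bis(triisopropylsilyloxy)benzaldehyde; 3 trans-1-methoxy-3-(trimethylsilyloxy)buta-1,3-diene (Danishefsky's diene)
Product: 5 racemic 2-[3,4-bis(triisopropylsilyloxy)phenyl]-2,3-dihydro-4H-pyran-4-one, via methoxy silyloxy dihydropyran cycloadduct 4 (not isolated)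
Conditions: ZnCl2 (cat.), THF, 25 °C; then TFA (cat.), CH2Cl2, 0 °C
Reagents that add atoms: none
Why: Lewis-acid-catalysed hetero-Diels–Alder reaction of an aryl aldehyde with Danishefsky's diene, then acid-induced loss of methanol and the silyl group from the cycloadduct, is the standard entry to 2-aryl-dihydropyranones; the C2 centre forms racemic, which is acceptable because it becomes sp2 in step 10.

Step 3
Reactants: 5 racemic 2-[3,4-bis(triisopropylsilyloxy)phenyl]-2,3-dihydro-4H-pyran-4-one
Product: 6 racemic cis-2-[3,4-bis(triisopropylsilyloxy)phenyl]-3,4-dihydro-2H-pyran-4-ol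
Conditions: NaBH4, CeCl3·7H2O, MeOH/CH2Cl2, −78 °C; basic work-up
Reagents that add atoms: none
Why: Luche reduction gives clean 1,2-reduction of the vinylogous ester, hydride adding to the face that leaves the pseudo-equatorial alcohol cis to the C2 aryl group; the C4 configuration is of no consequence because C4 is oxidised in step 9.

Step 4
Reactants: 6 racemic cis-2-[3,4-bis(triisopropylsilyloxy)phenyl]-3,4-dihydro-2H-pyran-4-ol
Product: 7 racemic cis-2-[3,4-bis(triisopropylsilyloxy)phenyl]-4-(triethylsilyloxy)-3,4-dihydro-2H-pyran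
Conditions: TESCl, imidazole, CH2Cl2, 0 °C
Reagents that add atoms: triethylsilyl chloride, CC[Si](Cl)(CC)CC
Why: Standard silylation of a secondary allylic alcohol under basic conditions that leave the acid-sensitive enol ether untouched.

Step 5
Reactants: 7 racemic cis-2-[3,4-bis(triisopropylsilyloxy)phenyl]-4-(triethylsilyloxy)-3,4-dihydro-2H-pyran; 8 dimethyl squarate
Product: 10 4-hydroxy-2,3-dimethoxy-4-{cis-2-[3,4-bis(triisopropylsilyloxy)phenyl]-4-(triethylsilyloxy)-3,4-dihydro-2H-pyran-6-yl}cyclobut-2-en-1-one (both carbinol epimers), via 6-lithiodihydropyran 9 (not isolated)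
Conditions: t-BuLi, THF, −78 → −10 °C; then cannulation into 8, THF, −78 °C; aq. NH4Cl at −78 °C; Et3N-washed silica
Reagents that add atoms: none
Why: α-Lithiation of a cyclic enol ether at the vinylic C6–H next to oxygen (as for dihydropyrans and glycals) and 1,2-addition of the vinyllithium to one carbonyl of dimethyl squarate at −78 °C are both established; the new carbinol centre forms unselectively and later becomes aromatic C8.

Step 6
Reactants: 10 4-hydroxy-2,3-dimethoxy-4-{cis-2-[3,4-bis(triisopropylsilyloxy)phenyl]-4-(triethylsilyloxy)-3,4-dihydro-2H-pyran-6-yl}cyclobut-2-en-1-one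
Product: 13 racemic cis-5,8-dihydroxy-6,7-dimethoxy-4-(triethylsilyloxy)-2-[3,4-bis(triisopropylsilyloxy)phenyl]chroman, via dienylketene 11 (not isolated), via cyclohexadienone 12 (not isolated)
Conditions: toluene (degassed), 110 °C, argon
Reagents that add atoms: none
Why: Thermal conrotatory 4π opening of the cyclobutenone at its carbonyl–carbinol bond gives dienylketene 11, in which the ketene is conjugated through the dimethoxy alkene with the C8a=C4a enol ether. Disrotatory 6π electrocyclisation closes the six-membered ring A by joining the ketene carbon (future C5) to C4a, and enolisation of cyclohexadienone 12 gives the aromatic 5,8-hydroquinone; this is the known ring expansion of 4-alkenyl-4-hydroxycyclobutenones to hydroquinones (Moore rearrangement), applied here to a 6-dihydropyranyl adduct. No lasting stereocentre is created, because the carbinol carbon and the transient C4a centre both become aromatic and the cis C2/C4 pair of ring C is untouched. The selectivity needed is torquoselectivity: the donor hydroxyl on the carbinol carbon rotates outward, which turns the dihydropyranyl group inward, cis to the ketene, so that closure is possible and lactonisation by the hydroxyl is not. Regiochemistry is fixed by connectivity, since C4a is the only free terminus of the triene, so the carbinol carbon becomes C8 next to O1 and the ketene carbon becomes C5 next to C4. Neutral, oxygen-free toluene at 110 °C should spare the air-sensitive hydroquinone and the benzylic C4 silyl ether.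

Step 7
Reactants: 13 racemic cis-5,8-dihydroxy-6,7-dimethoxy-4-(triethylsilyloxy)-2-[3,4-bis(triisopropylsilyloxy)phenyl]chroman (used crude, without exposure to air)
Product: 14 racemic cis-5,6,7,8-tetramethoxy-4-(triethylsilyloxy)-2-[3,4-bis(triisopropylsilyloxy)phenyl]chroman
Conditions: MeI, K2CO3, acetone (degassed), 50 °C, argon
Reagents that add atoms: iodomethane, CI
Why: Williamson O-methylation of both phenols under carbonate conditions that aryl triisopropylsilyl ethers tolerate; exclusion of air prevents oxidation of the hydroquinone dianion to the quinone.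

Step 8
Reactants: 14 racemic cis-5,6,7,8-tetramethoxy-4-(triethylsilyloxy)-2-[3,4-bis(triisopropylsilyloxy)phenyl]chroman
Product: 15 racemic cis-5,6,7,8-tetramethoxy-2-[3,4-bis(triisopropylsilyloxy)phenyl]chroman-4-ol
Conditions: AcOH/THF/H2O (3:1:1), 25 °C
Reagents that add atoms: none
Why: Acid hydrolysis cleaves a secondary triethylsilyl ether far faster than aryl triisopropylsilyl ethers, and in aqueous medium any ionisation at benzylic C4 would return the same alcohol (its configuration is irrelevant).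

Step 9
Reactants: 15 racemic cis-5,6,7,8-tetramethoxy-2-[3,4-bis(triisopropylsilyloxy)phenyl]chroman-4-ol
Product: 16 racemic 5,6,7,8-tetramethoxy-2-[3,4-bis(triisopropylsilyloxy)phenyl]chroman-4-one (flavanone)
Conditions: Dess–Martin periodinane, CH2Cl2, 0 → 25 °C
Reagents that add atoms: none
Why: Dess–Martin oxidation of a secondary benzylic alcohol to the aryl ketone proceeds under near-neutral conditions that spare the silyl ethers and the electron-rich ring A.

Step 10
Reactants: 16 racemic 5,6,7,8-tetramethoxy-2-[3,4-bis(triisopropylsilyloxy)phenyl]chroman-4-one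
Product: 17 5,6,7,8-tetramethoxy-2-[3,4-bis(triisopropylsilyloxy)phenyl]-4H-chromen-4-one (flavone)
Conditions: DDQ, 1,4-dioxane, 100 °C
Reagents that add atoms: none
Why: DDQ dehydrogenation of a flavanone to the flavone, by hydride abstraction from the doubly activated C2–H (benzylic and α to O1) and loss of a C3 proton, is a standard flavonoid transformation and removes the last stereocentre.

Step 11
Reactants: 17 5,6,7,8-tetramethoxy-2-[3,4-bis(triisopropylsilyloxy)phenyl]-4H-chromen-4-one
Product: 18 2-(3,4-dihydroxyphenyl)-5,6,7,8-tetramethoxy-4H-chromen-4-one (target)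
Conditions: Bu4NF, AcOH, THF, 0 °C
Reagents that add atoms: none
Why: Fluoride cleaves both aryl silyl ethers through pentacoordinate silicon, and the acetic acid buffer keeps the liberated catechol protonated and safe from air oxidation.

Compound list
1 | 3,4-dihydroxybenzaldehyde | O=Cc1ccc(O)c(O)c1 | starting material
2 | 3,4-bis(triisopropylsilyloxy)benzaldehyde | O=Cc1ccc(O[Si](C(C)C)(C(C)C)C(C)C)c(O[Si](C(C)C)(C(C)C)C(C)C)c1 | intermediate
3 | trans-1-methoxy-3-(trimethylsilyloxy)buta-1,3-diene | CO/C=C/C(=C)O[Si](C)(C)C | starting material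
4 | 2-[3,4-bis(triisopropylsilyloxy)phenyl]-6-methoxy-4-(trimethylsilyloxy)-3,6-dihydro-2H-pyran (racemic, both acetal epimers) | COC1C=C(O[Si](C)(C)C)C[C@H](c2ccc(O[Si](C(C)C)(C(C)C)C(C)C)c(O[Si](C(C)C)(C(C)C)C(C)C)c2)O1 | intermediate (not isolated)
5 | 2-[3,4-bis(triisopropylsilyloxy)phenyl]-2,3-dihydro-4H-pyran-4-one (racemic) | O=C1C=CO[C@@H](c2ccc(O[Si](C(C)C)(C(C)C)C(C)C)c(O[Si](C(C)C)(C(C)C)C(C)C)c2)C1 | intermediate
6 | cis-2-[3,4-bis(triisopropylsilyloxy)phenyl]-3,4-dihydro-2H-pyran-4-ol (racemic) | O[C@H]1C=CO[C@@H](c2ccc(O[Si](C(C)C)(C(C)C)C(C)C)c(O[Si](C(C)C)(C(C)C)C(C)C)c2)C1 | intermediate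
7 | cis-2-[3,4-bis(triisopropylsilyloxy)phenyl]-4-(triethylsilyloxy)-3,4-dihydro-2H-pyran (racemic) | CC[Si](CC)(CC)O[C@H]1C=CO[C@@H](c2ccc(O[Si](C(C)C)(C(C)C)C(C)C)c(O[Si](C(C)C)(C(C)C)C(C)C)c2)C1 | intermediate
8 | dimethyl squarate (3,4-dimethoxycyclobut-3-ene-1,2-dione) | COC1=C(OC)C(=O)C1=O | starting material
9 | cis-2-[3,4-bis(triisopropylsilyloxy)phenyl]-6-lithio-4-(triethylsilyloxy)-3,4-dihydro-2H-pyran | [Li]C1=C[C@H](O[Si](CC)(CC)CC)C[C@H](c2ccc(O[Si](C(C)C)(C(C)C)C(C)C)c(O[Si](C(C)C)(C(C)C)C(C)C)c2)O1 | intermediate (not isolated)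
10 | 4-hydroxy-2,3-dimethoxy-4-{cis-2-[3,4-bis(triisopropylsilyloxy)phenyl]-4-(triethylsilyloxy)-3,4-dihydro-2H-pyran-6-yl}cyclobut-2-en-1-one (carbinol centre undefined) | COC1=C(OC)C(O)(C2=C[C@H](O[Si](CC)(CC)CC)C[C@H](c3ccc(O[Si](C(C)C)(C(C)C)C(C)C)c(O[Si](C(C)C)(C(C)C)C(C)C)c3)O2)C1=O | intermediate
11 | 4-hydroxy-2,3-dimethoxy-4-(dihydropyran-6-yl)buta-1,3-dien-1-one, dihydropyranyl cis to the ketene (dienylketene) | O=C=C(OC)/C(OC)=C(/O)C1=C[C@H](O[Si](CC)(CC)CC)C[C@H](c2ccc(O[Si](C(C)C)(C(C)C)C(C)C)c(O[Si](C(C)C)(C(C)C)C(C)C)c2)O1 | intermediate (not isolated)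
12 | 8-hydroxy-6,7-dimethoxy-4-(triethylsilyloxy)-2-[3,4-bis(triisopropylsilyloxy)phenyl]-2,3,4,4a-tetrahydro-5H-chromen-5-one (C4a undefined) | COC1=C(OC)C(O)=C2O[C@@H](c3ccc(O[Si](C(C)C)(C(C)C)C(C)C)c(O[Si](C(C)C)(C(C)C)C(C)C)c3)C[C@@H](O[Si](CC)(CC)CC)C2C1=O | intermediate (not isolated)
13 | cis-5,8-dihydroxy-6,7-dimethoxy-4-(triethylsilyloxy)-2-[3,4-bis(triisopropylsilyloxy)phenyl]chroman (racemic) | COc1c(OC)c(O)c2O[C@@H](c3ccc(O[Si](C(C)C)(C(C)C)C(C)C)c(O[Si](C(C)C)(C(C)C)C(C)C)c3)C[C@@H](O[Si](CC)(CC)CC)c2c1O | intermediate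
14 | cis-5,6,7,8-tetramethoxy-4-(triethylsilyloxy)-2-[3,4-bis(triisopropylsilyloxy)phenyl]chroman (racemic) | COc1c(OC)c(OC)c2O[C@@H](c3ccc(O[Si](C(C)C)(C(C)C)C(C)C)c(O[Si](C(C)C)(C(C)C)C(C)C)c3)C[C@@H](O[Si](CC)(CC)CC)c2c1OC | intermediate
15 | cis-5,6,7,8-tetramethoxy-2-[3,4-bis(triisopropylsilyloxy)phenyl]chroman-4-ol (racemic) | COc1c(OC)c(OC)c2O[C@@H](c3ccc(O[Si](C(C)C)(C(C)C)C(C)C)c(O[Si](C(C)C)(C(C)C)C(C)C)c3)C[C@@H](O)c2c1OC | intermediate
16 | 5,6,7,8-tetramethoxy-2-[3,4-bis(triisopropylsilyloxy)phenyl]chroman-4-one (racemic) | COc1c(OC)c(OC)c2O[C@@H](c3ccc(O[Si](C(C)C)(C(C)C)C(C)C)c(O[Si](C(C)C)(C(C)C)C(C)C)c3)CC(=O)c2c1OC | intermediate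
17 | 5,6,7,8-tetramethoxy-2-[3,4-bis(triisopropylsilyloxy)phenyl]-4H-chromen-4-one | COc1c(OC)c(OC)c2c(=O)cc(-c3ccc(O[Si](C(C)C)(C(C)C)C(C)C)c(O[Si](C(C)C)(C(C)C)C(C)C)c3)oc2c1OC | intermediate
18 | 2-(3,4-dihydroxyphenyl)-5,6,7,8-tetramethoxy-4H-chromen-4-one | COc1c(OC)c(OC)c2c(=O)cc(-c3ccc(O)c(O)c3)oc2c1OC | target

Total step count: 11. Longest linear sequence: 11 steps (1 → 18); 3 and 8 enter as purchased.

Steps most likely to fail

Step 5. The risk is that t-BuLi removes the benzylic C2–H (also α to oxygen) or a silyl alkyl proton instead of the vinylic C6–H, followed by fragmentation of ring C, so that little vinyllithium reaches the squarate. The fallback sets out from 7 and returns at 9, replacing deprotonation by tin–lithium exchange. Oxidation of the enol ether of 7 with pyridinium chlorochromate (C5H5NH[CrO3Cl]) in CH2Cl2, a known enol-ether-to-lactone oxidation, should give the δ-lactone cis-6-[3,4-bis(triisopropylsilyloxy)phenyl]-4-(triethylsilyloxy)tetrahydro-2H-pyran-2-one F1. Enolisation with KN(SiMe3)2 in THF/HMPA at −78 °C and trapping with (PhO)2P(O)Cl should give the ketene acetal phosphate diphenyl {cis-2-[3,4-bis(triisopropylsilyloxy)phenyl]-4-(triethylsilyloxy)-3,4-dihydro-2H-pyran-6-yl} phosphate F2. Coupling with Me3SnSnMe3, Pd(PPh3)4 (zerovalent palladium) and LiCl in THF should give the vinylstannane trimethyl{cis-2-[3,4-bis(triisopropylsilyloxy)phenyl]-4-(triethylsilyloxy)-3,4-dihydro-2H-pyran-6-yl}stannane F3. MeLi in THF at −78 °C then generates vinyllithium 9 without any C–H deprotonation, and 9 is added to 8 as in step 5.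

Step 6. The risk is that ring opening is not fully torquoselective and the ketene is captured by the carbinol oxygen (lactonisation to a butenolide), or that the hydroquinone is lost to air oxidation during isolation. The fallback sets out from 10 and returns at 14, using a capped carbinol. Methylation of the tertiary hydroxyl with MeI, Ag2O and K2CO3 in MeCN at 25 °C should give 2,3,4-trimethoxy-4-{cis-2-[3,4-bis(triisopropylsilyloxy)phenyl]-4-(triethylsilyloxy)-3,4-dihydro-2H-pyran-6-yl}cyclobut-2-en-1-one F4. Heating F4 in toluene runs the same 4π/6π sequence and should give the monophenol cis-5-hydroxy-6,7,8-trimethoxy-4-(triethylsilyloxy)-2-[3,4-bis(triisopropylsilyloxy)phenyl]chroman F5, which cannot lactonise and is not oxidised to a quinone. A single methylation (MeI, K2CO3, acetone) gives 14.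

Step 10. The risk is that hydride abstraction by DDQ stalls at partial conversion, or that the quinone attacks the electron-rich rings on prolonged heating. The fallback sets out from 16 and returns at 17 by a Saegusa–Ito sequence. TMSOTf and Et3N in CH2Cl2 at 0 °C should give the silyl enol ether 5,6,7,8-tetramethoxy-4-(trimethylsilyloxy)-2-[3,4-bis(triisopropylsilyloxy)phenyl]-2H-chromene F6. Treatment with Pd(OAc)2 (divalent palladium) in MeCN at 25 °C effects β-hydride elimination from the palladium enolate to give 17.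

Further compounds
F1 | step 5 | cis-6-[3,4-bis(triisopropylsilyloxy)phenyl]-4-(triethylsilyloxy)tetrahydro-2H-pyran-2-one | O=C1C[C@H](O[Si](CC)(CC)CC)C[C@H](c2ccc(O[Si](C(C)C)(C(C)C)C(C)C)c(O[Si](C(C)C)(C(C)C)C(C)C)c2)O1
F2 | step 5 | diphenyl {cis-2-[3,4-bis(triisopropylsilyloxy)phenyl]-4-(triethylsilyloxy)-3,4-dihydro-2H-pyran-6-yl} phosphate | O=P(Oc1ccccc1)(Oc1ccccc1)OC1=C[C@H](O[Si](CC)(CC)CC)C[C@H](c2ccc(O[Si](C(C)C)(C(C)C)C(C)C)c(O[Si](C(C)C)(C(C)C)C(C)C)c2)O1
F3 | step 5 | trimethyl{cis-2-[3,4-bis(triisopropylsilyloxy)phenyl]-4-(triethylsilyloxy)-3,4-dihydro-2H-pyran-6-yl}stannane | C[Sn](C)(C)C1=C[C@H](O[Si](CC)(CC)CC)C[C@H](c2ccc(O[Si](C(C)C)(C(C)C)C(C)C)c(O[Si](C(C)C)(C(C)C)C(C)C)c2)O1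
F4 | step 6 | 2,3,4-trimethoxy-4-{cis-2-[3,4-bis(triisopropylsilyloxy)phenyl]-4-(triethylsilyloxy)-3,4-dihydro-2H-pyran-6-yl}cyclobut-2-en-1-one | COC1=C(OC)C(OC)(C2=C[C@H](O[Si](CC)(CC)CC)C[C@H](c3ccc(O[Si](C(C)C)(C(C)C)C(C)C)c(O[Si](C(C)C)(C(C)C)C(C)C)c3)O2)C1=O
F5 | step 6 | cis-5-hydroxy-6,7,8-trimethoxy-4-(triethylsilyloxy)-2-[3,4-bis(triisopropylsilyloxy)phenyl]chroman | COc1c(OC)c(OC)c2O[C@@H](c3ccc(O[Si](C(C)C)(C(C)C)C(C)C)c(O[Si](C(C)C)(C(C)C)C(C)C)c3)C[C@@H](O[Si](CC)(CC)CC)c2c1O
F6 | step 10 | 5,6,7,8-tetramethoxy-4-(trimethylsilyloxy)-2-[3,4-bis(triisopropylsilyloxy)phenyl]-2H-chromene | COc1c(OC)c(OC)c2O[C@@H](c3ccc(O[Si](C(C)C)(C(C)C)C(C)C)c(O[Si](C(C)C)(C(C)C)C(C)C)c3)C=C(O[Si](C)(C)C)c2c1OC
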